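The target is cut at the bond between the bis-indolyl methine carbon and C2 of the 3-(2-acetoxyethyl)indole ring. That methine also sits on C3 of the second indole. It is therefore the former benzylic carbinol carbon of an indole-3-glycerol unit, and the nitrogen lone pair of that ring can expel the hydroxyl to give a 3-alkylideneindoleninium ion. In one operation a chiral phosphoric acid ionises the carbinol and tryptophol acetate captures the cation at its free C2. This joins both monomers and sets the methine stereocentre. The precursor is an acetonide-protected indol-3-yl glycerol whose glycol stereocentre derives from D-mannitol. Mild ketal hydrolysis finishes the synthesis.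

Key step: step 4

Stereochemical remark: the target is (1S,2S). Its glycol carbon has the spatial arrangement of C2 of (R)-glyceraldehyde acetonide. The descriptor changes from R to S only because CH2O outranks the diaryl-substituted methine carbon. With the indol-2-yl group in the zigzag chain, indol-3-yl and OH are anti.

Catalyst choice: it cannot be deduced with confidence which antipode of the phosphoric acid reinforces attack on the required face of the cation. TRIP is used as the enantiomer that a small test of both antipodes shows to form the matched pair.

Step 1
Reactants: 1 1,2:5,6-di-O-isopropylidene-D-mannitol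
Product: 2 (R)-2,3-O-isopropylideneglyceraldehyde
Conditions: NaIO4, sat. aq NaHCO3, CH2Cl2, rt; dried, concentrated cold, used the same day
Reagents that add atoms: none
Why: Malaprade periodate cleavage of the central vicinal diol splits the C2-symmetric 1 into two molecules of 2 without touching the dioxolane stereocentre, and the bicarbonate buffer and immediate use guard against ketal loss, epimerisation and oligomerisation.

Step 2
Reactants: 2 (R)-2,3-O-isopropylideneglyceraldehyde; 3 indole
Product: 5 [(4R)-2,2-dimethyl-1,3-dioxolan-4-yl](1H-indol-3-yl)methanol as a mixture of carbinol epimers, via indol-1-ylmagnesium bromide 4 (not isolated)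
Conditions: EtMgBr (1.0 equiv), Et2O, 0 °C → rt; cannulated into 2 (1.3 equiv), CH2Cl2, −40 → −10 °C; aq NH4Cl/NH3 (pH 8); Et3N-deactivated SiO2, stored cold, used promptly
Reagents that add atoms: ethylmagnesium bromide, CC[Mg]Br (its MgBr is carried only by 4 and is lost on work-up; nothing of it remains in 5)
Why: Indolyl Grignard addition to an aldehyde, in which the tight N–Mg bond of 4 in a weakly coordinating medium directs the carbonyl carbon to C3; inverse addition to a slight excess of cold aldehyde and a mildly basic quench hold back elimination of the magnesium alkoxide and a second indole addition, and the new carbinol centre is left uncontrolled because step 4 erases it.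

Step 3
Reactants: 6 tryptophol
Product: 7 tryptophol acetate (2-(1H-indol-3-yl)ethyl acetate)
Conditions: Ac2O (1.2 equiv), pyridine, CH2Cl2, 0 °C → rt, no DMAP
Reagents that add atoms: acetic anhydride, CC(=O)OC(C)=O
Why: Pyridine-mediated O-acylation, in which the primary alcohol reacts far faster than the indole N–H, which stays free in the absence of DMAP or a strong base; no stereocentre is involved.

Step 4
Reactants: 5 [(4R)-2,2-dimethyl-1,3-dioxolan-4-yl](1H-indol-3-yl)methanol; 7 tryptophol acetate
Product: 9 colletotryptin C acetonide, via 3-alkylideneindoleninium cation 8 (not isolated)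
Conditions: TRIP (10 mol %, its handedness selected for the (S)-methine), 7 (3 equiv), 4 Å MS, toluene/CH2Cl2 4:1, −30 °C, 5 added over 4 h by syringe pump; Et3N quench; SiO2 (removal of the methine epimer, recovery of excess 7)
Reagents that add atoms: none
Why: The phosphoric acid protonates the hydroxyl of 5 and water leaves with push from the indole nitrogen, so both carbinol epimers converge on the planar vinylogous iminium ion 8, held to the chiral phosphate by N–H···O hydrogen bonding; 7, whose C3 is occupied, bonds through C2 (directly, or by C3 attack and 1,2-shift) and loses a proton to restore the indole. This is the Brønsted acid catalysed dehydrative Friedel–Crafts substitution of 3-indolylmethanols by indoles, established also for 3-substituted indoles reacting at C2, and only the level of facial control next to a dioxolane has to be found by experiment. No ring is closed. The one new stereocentre, the (S)-methine, results from attack on the face of 8 that lies anti to the dioxolane C–O bond in the Felkin–Anh rotamer; because the allylic-strain rotamer, with the dioxolane C–H eclipsing the exocyclic C=C, exposes the opposite face, the substrate bias alone is not trusted, so the phosphate counter-ion, which also binds the N–H of 7, is the intended controller, and the minor epimer is a diastereomer removable on silica. C2 over N1 selectivity follows from the acidic medium and the blocked C3, cross-coupling over self-coupling follows from the excess of 7 and the slow addition of 5, and the glycol centre is preserved because low temperature and sieves disfavour proton loss to the enol ether and ketal hydrolysis. The acetate keeps the side-chain oxygen from closing onto a C3 adduct as a furoindoline.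

Step 5
Reactants: 9 colletotryptin C acetonide
Product: 10 colletotryptin C
Conditions: AcOH/H2O 4:1, 35–40 °C, Ar, dark; toluene azeotrope below 35 °C
Reagents that add atoms: none
Why: Acid-catalysed ketal hydrolysis, in which dilute acetic acid cleaves a terminal isopropylidene ketal under conditions that spare a primary acetate and the bis-indolyl methine, acyl exchange with the medium is degenerate, and no bond to either stereocentre is broken.

Compound list
1 | 1,2:5,6-di-O-isopropylidene-D-mannitol | CC1(C)OC[C@@H](O1)[C@@H](O)[C@H](O)[C@H]1COC(C)(C)O1 | starting material
2 | (R)-2,3-O-isopropylideneglyceraldehyde [(4R)-2,2-dimethyl-1,3-dioxolane-4-carbaldehyde] | O=C[C@H]1COC(C)(C)O1 | intermediate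
3 | indole | c1ccc2[nH]ccc2c1 | starting material
4 | indol-1-ylmagnesium bromide (formed in the flask) | Br[Mg]n1ccc2ccccc12 | intermediate
5 | [(4R)-2,2-dimethyl-1,3-dioxolan-4-yl](1H-indol-3-yl)methanol, both carbinol epimers | OC(c1c[nH]c2ccccc12)[C@H]1COC(C)(C)O1 | intermediate
6 | tryptophol [2-(1H-indol-3-yl)ethanol] | OCCc1c[nH]c2ccccc12 | starting material
7 | tryptophol acetate [2-(1H-indol-3-yl)ethyl acetate] | CC(=O)OCCc1c[nH]c2ccccc12 | intermediate
8 | 3-{[(4S)-2,2-dimethyl-1,3-dioxolan-4-yl]methylidene}-3H-indol-1-ium (formed in the flask; counter-ion is the catalyst phosphate, C=C geometry not fixed) | C(=C1C=[NH+]c2ccccc12)[C@H]1COC(C)(C)O1 | intermediate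
9 | colletotryptin C acetonide, 2-{2-[(S)-[(4S)-2,2-dimethyl-1,3-dioxolan-4-yl](1H-indol-3-yl)methyl]-1H-indol-3-yl}ethyl acetate | CC(=O)OCCc1c([C@H](c2c[nH]c3ccccc23)[C@H]2COC(C)(C)O2)[nH]c2ccccc12 | intermediate
10 | colletotryptin C, 2-{2-[(1S,2S)-2,3-dihydroxy-1-(1H-indol-3-yl)propyl]-1H-indol-3-yl}ethyl acetate | CC(=O)OCCc1c([C@H](c2c[nH]c3ccccc23)[C@H](O)CO)[nH]c2ccccc12 | target

Total steps: 5. Longest linear sequence: 4 steps (1 → 2 → 5 → 9 → 10, that is steps 1, 2, 4 and 5). Step 3 is a one-step side branch.

Steps most likely to fail

**Step 4.**
- Facial discrimination at the planar cation may be weak.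
- Capture at the only moderately nucleophilic C2 may be outrun by self-condensation of the carbinol, by proton loss from the dioxolane carbon (erosion of the glycol centre) or by ketal cleavage.
- The fallback stores the electrophile as a sulfone instead of an alcohol and gives up catalyst control. It sets out from 2 and 3.
- Three-component condensation with p-toluenesulfinic acid (cat. TsOH, EtOAc, rt) should give the bench-stable 3-{[(4R)-2,2-dimethyl-1,3-dioxolan-4-yl](tosyl)methyl}indole F1. It belongs to a known class of alkylideneindolenine precursors.
- A Lewis acid that abstracts the sulfinate (InBr3 or montmorillonite K10, CH2Cl2, −20 °C → rt) in the presence of excess 7 releases the same cation. No Brønsted acid is needed and no water forms.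
- Friedel–Crafts capture at C2 of 7 then comes back to the route at 9.
- Facial control then rests on the dioxolane alone. The two methine epimers are diastereomers and are parted by chromatography or crystallisation.
- This path also bypasses step 2.

**Step 2.**
- The magnesium alkoxide may eliminate and take up a second indole (symmetrical bis-indolyl by-product formation).
- Attack may occur at nitrogen.
- The N–H carbinol may ionise during work-up or on silica.
- The fallback replaces the ambident N-metallated indole by a C3 carbanion of an N-silyl indole. It sets out from 2.
- Bought 3-bromo-1-(triisopropylsilyl)indole F2 undergoes bromine–lithium exchange (t-BuLi, 2 equiv, THF, −78 °C) to 3-lithio-1-(triisopropylsilyl)indole F3. The bulky silyl group keeps it from isomerising to the 2-lithio species.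
- Addition to 2 should give the N-silyl carbinol F4. Its shielded nitrogen makes it stable to chromatography and storage.
- TBAF (THF, 0 °C) removes the silyl group under non-acidic conditions just before use, and the route is rejoined at 5.

**Step 5.**
- Ketal cleavage may be slow enough that partial loss of the acetate, acetylation of the liberated diol by the medium or acyl scrambling sets in.
- The fallback stops sparing the ester and reinstalls it regioselectively. It sets out from 9.
- The hydrolysis is run without regard for the acetate, and the crude mixture is treated with K2CO3 in MeOH. This should converge all material on the deacetylated triol F5.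
- Phenylboronic acid (CH2Cl2, MgSO4, rt) masks only the 1,2-diol, as the cyclic phenylboronate F6.
- Ac2O/pyridine acetylates the remaining primary alcohol to give the boronate acetate F7.
- Neutral transesterification with pinacol (CH2Cl2, rt) frees the diol, and the route is rejoined at 10.

Further compounds
F1 | step 4 | 3-{[(4R)-2,2-dimethyl-1,3-dioxolan-4-yl](4-methylbenzenesulfonyl)methyl}-1H-indole, both sulfone epimers | Cc1ccc(cc1)S(=O)(=O)C(c1c[nH]c2ccccc12)[C@H]1COC(C)(C)O1
F2 | step 2 | 3-bromo-1-(triisopropylsilyl)-1H-indole (bought) | CC(C)[Si](C(C)C)(C(C)C)n1cc(Br)c2ccccc12
F3 | step 2 | 3-lithio-1-(triisopropylsilyl)-1H-indole | CC(C)[Si](C(C)C)(C(C)C)n1cc([Li])c2ccccc12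
F4 | step 2 | [(4R)-2,2-dimethyl-1,3-dioxolan-4-yl][1-(triisopropylsilyl)-1H-indol-3-yl]methanol, both carbinol epimers | CC(C)[Si](C(C)C)(C(C)C)n1cc(C(O)[C@H]2COC(C)(C)O2)c2ccccc12
F5 | step 5 | (2S,3S)-3-[3-(2-hydroxyethyl)-1H-indol-2-yl]-3-(1H-indol-3-yl)propane-1,2-diol | OCCc1c([C@H](c2c[nH]c3ccccc23)[C@H](O)CO)[nH]c2ccccc12
F6 | step 5 | 2-{2-[(S)-(1H-indol-3-yl)[(4S)-2-phenyl-1,3,2-dioxaborolan-4-yl]methyl]-1H-indol-3-yl}ethanol | OCCc1c([C@H](c2c[nH]c3ccccc23)[C@H]2COB(c3ccccc3)O2)[nH]c2ccccc12
F7 | step 5 | 2-{2-[(S)-(1H-indol-3-yl)[(4S)-2-phenyl-1,3,2-dioxaborolan-4-yl]methyl]-1H-indol-3-yl}ethyl acetate | CC(=O)OCCc1c([C@H](c2c[nH]c3ccccc23)[C@H]2COB(c3ccccc3)O2)[nH]c2ccccc12
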